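**Retrosynthetic overview**

1. Target ⇐ angeloylation of the C9/C12 diol ⇐ Evans–Tishchenko reduction (gives C11–OAc and C9–OH) ⇐ hydroxyl-directed reduction of a tricyclic 1,3-diketone.
2. Cyclobutane (C3–C8 bond, formed last) ⇐ transannular oxidative coupling of two enolate carbons: C3 (α′ of the enone) and C8 (γ of the ring B diketone).
3. Ring B (seven-membered, formed second) ⇐ Claisen cyclisation of a C9 methyl ketone onto the C11 ester; C4 carbonyl ⇐ allylic oxidation.
4. C2–C1 and C7–C8 bonds ⇐ two suprafacial [3,3] shifts (Ireland–Claisen, Carroll) from the cis-diol oxygens of (1S,2R)-3-methylcyclohexa-3,5-diene-1,2-diol.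
5. Ring A (formed first, source of all chirality) ⇐ enzymatic cis-dihydroxylation of toluene. Ring order: A, B, cyclobutane.

Assumption (numbering): core carbons are labelled as they occur in the target SMILES: C12H2(OAng)–C1(CH3)–C2H–C3H–C4(=O)–C5H=C6(CH3)–C7H–C8(CH3)–C9H(OAng)–C10H2–C11H(OAc); ring A = C2–C7; ring B = C1, C2, C7–C11; "β face" = the face of ring A that carries the two hydroxyls of 2.

Note: numbered reactants are not repeated under "Reagents that add atoms"; acid 5 is racemic and C8 is an epimer mixture in 13–17, because both centres become planar later.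

**Route**

Step 1
Reactants: 1 toluene
Product: 2 (1S,2R)-3-methylcyclohexa-3,5-diene-1,2-diol
Conditions: whole cells of E. coli JM109 (pDTG601) expressing toluene dioxygenase, air, glucose, phosphate buffer pH 7, 35 °C
Reagents that add atoms: dioxygen, O=O
Why: enzymatic arene cis-dihydroxylation delivers both oxygens to one face and gives the (1S,2R) diol in high ee, the only source of absolute configuration in the route.

Step 2
Reactants: 3 methyl 3-hydroxy-2-methylpropanoate (racemic)
Product: 5 3-[(tert-butyldimethylsilyl)oxy]-2-methylpropanoic acid, via silyl ether methyl ester 4 (not isolated)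
Conditions: t-BuMe2SiCl, imidazole, DMF, 25 °C; then LiOH, THF/MeOH/H2O, 0–25 °C; dilute HCl work-up
Reagents that add atoms: t-BuMe2SiCl, CC(C)(C)[Si](C)(C)Cl; LiOH, [Li+].[OH-]
Why: routine silylation and saponification; the α-centre is planarised in step 4, so racemic material is sufficient.

Step 3
Reactants: 2 (1S,2R)-3-methylcyclohexa-3,5-diene-1,2-diol; 5 3-[(tert-butyldimethylsilyl)oxy]-2-methylpropanoic acid
Product: 6 (1S,6R)-6-hydroxy-5-methylcyclohexa-2,4-dien-1-yl 3-[(tert-butyldimethylsilyl)oxy]-2-methylpropanoate
Conditions: N,N'-dicyclohexylcarbodiimide (1.0 equiv), 4-(dimethylamino)pyridine (0.1 equiv), CH2Cl2, −20 °C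
Reagents that add atoms: none
Why: Steglich esterification; the hydroxyl remote from the ring methyl (the C4 oxygen) is the less hindered one and is acylated first, under neutral conditions that avoid aromatisation of the diene diol.

Step 4
Reactants: 6 dienyl monoester
Product: 10 dienol methyl ester (C1–C2 bond made), via silyl ketene acetal 7 (not isolated), via rearranged silyl ester 8 (not isolated), via hydroxy acid 9 (not isolated)
Conditions: LiN(iPr)2 (2.3 equiv), Me3SiCl (3 equiv, present from the start), THF–DMPU, −78 → 25 °C; pH 5 buffer; then Me3SiCHN2, PhMe–MeOH, 0 °C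
Reagents that add atoms: Me3SiCHN2, C[Si](C)(C)C=[N+]=[N-]
Why: Ireland–Claisen rearrangement; in-situ silylation prevents β-elimination of the silyloxy group, the suprafacial shift from the C4 oxygen across C4–C3=C2 places C1 on the β face of C2, and the boat-like transition state favoured by cyclohexenyl esters puts the small CH3 over the ring and CH2OSi outward (ketene acetal with CH2OSi cis to OSiMe3), which fixes the quaternary C1 as in the target; the acid is then methylated with the diazo reagent.

Step 5
Reactants: 10 dienol methyl ester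
Product: 11 cyclohexenol methyl ester
Conditions: 2-nitrobenzenesulfonylhydrazide, Et3N, CH2Cl2, 25 °C
Reagents that add atoms: none
Why: diimide reduction takes the cis-disubstituted C3=C4 alkene much faster than the trisubstituted C6=C7 alkene; this removes the aromatisation-prone skipped diene and leaves the C5 hydroxyl allylic to a single alkene, so the next [3,3] shift can only go to C7.

Step 6
Reactants: 11 cyclohexenol methyl ester; 12 ethyl 2-methyl-3-oxobutanoate
Product: 15 methyl ketone ester, via allylic keto ester 13 (not isolated), via keto acid 14 (not isolated)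
Conditions: 12 (3 equiv), 4-(dimethylamino)pyridine (0.2 equiv), xylenes, 140 °C, EtOH distilled off
Reagents that add atoms: none
Why: Carroll rearrangement (transesterification, [3,3] shift of the enol, decarboxylation); the suprafacial shift from the C5 oxygen puts the 3-oxobutan-2-yl chain on the β face of C7, cis to the C2 substituent, and moves the alkene to C5=C6; both C8 epimers are usable.

Step 7
Reactants: 15 methyl ketone ester
Product: 16 enone keto ester
Conditions: CrO3, 3,5-dimethylpyrazole, CH2Cl2, −20 °C
Reagents that add atoms: CrO3, O=[Cr](=O)=O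
Why: allylic oxidation with the hexavalent chromium–pyrazole complex converts the only allylic methylene (C4) into the conjugated ketone, as in pinene-to-verbenone oxidations; the other ring allylic position (C7) is a hindered methine.

Step 8
Reactants: 16 enone keto ester
Product: 17 cis-fused bicyclic trione
Conditions: LiN(iPr)2 (2.5 equiv), THF, −78 → 0 °C; aq NH4Cl
Reagents that add atoms: none
Why: Claisen (Dieckmann-type) cyclisation; the kinetic methyl-ketone enolate (C10) attacks the non-enolisable C11 ester, and the seven-membered 1,3-diketone is trapped as its enolate (the five-membered alternative through C8 cannot be deprotonated and reverts); the cis ring fusion is already set at C2 and C7.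

Step 9
Reactants: 17 cis-fused bicyclic trione
Product: 19 tricyclic trione silyl ether, via trilithium tris-enolate 18 (not isolated)
Conditions: LiN(iPr)2 (3.3 equiv), THF–DMPU, −78 → −20 °C; Fe(acac)3 (2.2 equiv), −78 → 25 °C; 1 M HCl
Reagents that add atoms: none
Why: Proposed new method: three deprotonations give the cross-conjugated C3 enolate of the enone and the C8/C10 dienolate of the 1,3-diketone; one-electron oxidation by trivalent iron at the electron-richest terminus (C8) gives an α-keto radical held about 3 Å from C3 in the cis-fused bicycle, radical–enolate combination closes the cyclobutane, and a second oxidation of the ketyl restores the C4 ketone, with the surviving diketonate as thermodynamic sink (disfavouring attack through C10); the ring B tether forces C9 to stay on the face of C1 and the C8 methyl over the enone, so C3 and C8 are set by geometry; closest known reactions are intramolecular oxidative enolate heterocouplings with Fe(acac)3 or copper carboxylates, cyclobutane-forming bis-enolate couplings, and γ,γ-coupling of 1,3-dicarbonyl dianions.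

Step 10
Reactants: 19 tricyclic trione silyl ether
Product: 20 tricyclic trione alcohol
Conditions: HF·pyridine, THF, 0 °C
Reagents that add atoms: none
Why: fluoride cleavage of the primary silyl ether; ketones and enone are inert.

Step 11
Reactants: 20 tricyclic trione alcohol
Product: 21 C11-hydroxy dione
Conditions: Me4NBH(OAc)3 (1.5 equiv), MeCN–AcOH, −30 °C
Reagents that add atoms: none
Why: hydroxyl-directed (Evans–Saksena) reduction; the borohydride bound to the C12 oxygen delivers hydride to the C11 carbonyl from the face of C12, giving C11–OH trans to CH2OH (cis to the C1 methyl); the C4 enone has no directing hydroxyl, and the cyclic borate formed at O11/O12 blocks onward delivery to C9.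

Step 12
Reactants: 21 C11-hydroxy dione; 22 acetaldehyde
Product: 23 C11 acetate diol
Conditions: SmI2 (0.3 equiv), THF, −10 °C, short reaction time
Reagents that add atoms: none
Why: Evans–Tishchenko reduction; the samarium-bound hemiacetal on the C11 oxygen transfers hydride intramolecularly to C9, giving the 1,3-anti diol as its C11 monoacetate, which sets C9 and differentiates the two secondary oxygens in one operation (low temperature limits acetyl migration).

Step 13
Reactants: 23 C11 acetate diol; 24 angelic acid
Product: 26 target CNP0364726.1, via mixed anhydride 25 (not isolated)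
Conditions: 24 (5 equiv), 2,4,6-Cl3C6H2COCl, Et3N, PhMe, 25 °C; then 23, 80 °C
Reagents that add atoms: none
Why: Yamaguchi-type esterification through the preformed mixed anhydride without nucleophilic catalyst acylates the primary C12 and secondary C9 hydroxyls while avoiding Z to E isomerisation of the angelate; the C11 acetate is untouched.

**Compound list**

1 | toluene | Cc1ccccc1 | starting material
2 | (1S,2R)-3-methylcyclohexa-3,5-diene-1,2-diol | CC1=CC=C[C@H](O)[C@@H]1O | intermediate
3 | methyl 3-hydroxy-2-methylpropanoate (racemic) | COC(=O)C(C)CO | starting material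
4 | methyl 3-[(tert-butyldimethylsilyl)oxy]-2-methylpropanoate (racemic) | COC(=O)C(C)CO[Si](C)(C)C(C)(C)C | intermediate
5 | 3-[(tert-butyldimethylsilyl)oxy]-2-methylpropanoic acid (racemic) | CC(CO[Si](C)(C)C(C)(C)C)C(O)=O | intermediate
6 | (1S,6R)-6-hydroxy-5-methylcyclohexa-2,4-dien-1-yl 3-[(tert-butyldimethylsilyl)oxy]-2-methylpropanoate (ester on the C4 oxygen; both epimers at the acyl α-carbon) | CC1=CC=C[C@H](OC(=O)C(C)CO[Si](C)(C)C(C)(C)C)[C@@H]1O | intermediate
7 | silyl ketene acetal of 6 (CH2OSi cis to OSiMe3) with the C5 hydroxyl as Me3Si ether | CC1=CC=C[C@H](O/C(O[Si](C)(C)C)=C(\C)CO[Si](C)(C)C(C)(C)C)[C@@H]1O[Si](C)(C)C | intermediate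
8 | trimethylsilyl ester of 9 carrying C5–OSiMe3 (product of the [3,3] shift) | CC1=C[C@H]([C@@](C)(CO[Si](C)(C)C(C)(C)C)C(=O)O[Si](C)(C)C)C=C[C@@H]1O[Si](C)(C)C | intermediate
9 | hydroxy acid: quaternary C1 (CH3, CH2OSi, CO2H) bonded to C2 of a 4-hydroxy-3-methylcyclohexa-2,5-dienyl ring, C2 and C5 substituents cis (β), C1 as in the target | CC1=C[C@H]([C@@](C)(CO[Si](C)(C)C(C)(C)C)C(O)=O)C=C[C@@H]1O | intermediate
10 | methyl ester of 9 | CC1=C[C@H]([C@@](C)(CO[Si](C)(C)C(C)(C)C)C(=O)OC)C=C[C@@H]1O | intermediate
11 | C3,C4-dihydro derivative of 10 (cyclohex-2-en-1-ol; C5–OH and C2 side chain cis) | CC1=C[C@H]([C@@](C)(CO[Si](C)(C)C(C)(C)C)C(=O)OC)CC[C@@H]1O | intermediate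
12 | ethyl 2-methyl-3-oxobutanoate (racemic) | CCOC(=O)C(C)C(C)=O | starting material
13 | 2-methyl-3-oxobutanoate ester of 11 at the C5 oxygen | CC1=C[C@H]([C@@](C)(CO[Si](C)(C)C(C)(C)C)C(=O)OC)CC[C@@H]1OC(=O)C(C)C(C)=O | intermediate
14 | keto acid: C7 (β, cis to the C2 chain) bears C8(CH3)(COCH3)(CO2H); alkene at C5=C6; C8 epimers | CC1=CCC[C@@H]([C@@](C)(CO[Si](C)(C)C(C)(C)C)C(=O)OC)[C@H]1C(C)(C(C)=O)C(O)=O | intermediate
15 | methyl 3-[(tert-butyldimethylsilyl)oxy]-2-methyl-2-[(1,2-cis)-3-methyl-2-(3-oxobutan-2-yl)cyclohex-3-en-1-yl]propanoate (C8 epimers) | CC1=CCC[C@@H]([C@@](C)(CO[Si](C)(C)C(C)(C)C)C(=O)OC)[C@H]1C(C)C(C)=O | intermediate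
16 | C4 ketone of 15 (3-methyl-5-oxo-2-(3-oxobutan-2-yl)cyclohex-3-en-1-yl ring; C8 epimers) | CC1=CC(=O)C[C@@H]([C@@](C)(CO[Si](C)(C)C(C)(C)C)C(=O)OC)[C@H]1C(C)C(C)=O | intermediate
17 | cis-fused bicyclo[5.4.0]undecene trione: ring A enone (C4=O, C5=C6–CH3), ring B 1,3-dione (C9=O, C11=O), C8–CH3 (epimers), C1 bearing CH3 and CH2OSi | CC1=CC(=O)C[C@@H]2[C@H]1C(C)C(=O)CC(=O)[C@]2(C)CO[Si](C)(C)C(C)(C)C | intermediate
18 | trilithium tris-enolate of 17 (C3=C4–OLi, C8=C9–OLi, C10=C11–OLi) | [Li+].[Li+].[Li+].CC1=CC([O-])=C[C@@H]2[C@H]1C(C)=C([O-])C=C([O-])[C@]2(C)CO[Si](C)(C)C(C)(C)C | intermediate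
19 | tricyclic trione: target skeleton (C3–C8 bond closed) with C9=O, C11=O and C12–OSi(t-Bu)Me2 | CC(C)(C)[Si](C)(C)OC[C@]1(C)[C@@H]2[C@H]3C(=O)C=C(C)[C@@H]2[C@@]3(C)C(=O)CC1=O | intermediate
20 | 19 with free C12–OH | OC[C@]1(C)[C@@H]2[C@H]3C(=O)C=C(C)[C@@H]2[C@@]3(C)C(=O)CC1=O | intermediate
21 | C11 alcohol (C11–OH trans to CH2OH), C9 and C4 ketones retained | OC[C@]1(C)[C@@H]2[C@H]3C(=O)C=C(C)[C@@H]2[C@@]3(C)C(=O)C[C@H]1O | intermediate
22 | acetaldehyde | CC=O | starting material
23 | C11 acetate, C9 alcohol (anti to the C11 oxygen), free C12–OH | OC[C@]1(C)[C@@H]2[C@H]3C(=O)C=C(C)[C@@H]2[C@@]3(C)[C@H](O)C[C@H]1OC(C)=O | intermediate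
24 | angelic acid, (Z)-2-methylbut-2-enoic acid | C/C=C(/C)C(O)=O | starting material
25 | angelic 2,4,6-trichlorobenzoic anhydride | C/C=C(/C)C(=O)OC(=O)c1c(Cl)cc(Cl)cc1Cl | intermediate
26 | CNP0364726.1 (C11 acetate, C9 and C12 angelates) | C/C=C(/C)C(=O)OC[C@]1(C)[C@@H]2[C@H]3C(=O)C=C(C)[C@@H]2[C@@]3(C)[C@H](OC(=O)/C(C)=C\C)C[C@H]1OC(C)=O | target

**Step count and risks**

Total step count: 13. Longest linear sequence: 12 (steps 1 and 3–13; step 2 is a one-step side branch).

Steps most likely to fail:

Step 9 (transannular oxidative enolate coupling). Risks are coupling through C10 (which would give a five-membered ring), intermolecular dimerisation, or failure to close the strained four-membered ring. Fallback, from 17 back to 19: trap the tris-enolate with Me3SiCl to give the tris(trimethylsilyl) enol ether F1, then treat it with PhI(OAc)2 and BF3·OEt2 in CH2Cl2 at −40 °C. The trivalent iodine reagent turns the C3 enol ether into an electrophilic α-iodanyl ketone (a two-electron enolonium), and the 2,4-bis(silyloxy)diene of ring B attacks it through its terminal carbon C8, the position at which such dienes react, so C10 stays out of play; aqueous work-up removes the remaining silyl groups and gives 19.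

Step 4 (Ireland–Claisen rearrangement). Risks are β-elimination of the silyloxy group, poor ketene acetal geometry, and a chair/boat mixture that would erode the C1 configuration. Fallback, from 6 back to 10: remove the silyl group with HF·pyridine to give the hydroxy ester F2; with LiN(iPr)2 (3.3 equiv) this forms a lithium-chelated β-oxido ester enolate of fixed geometry that cannot eliminate, and its dianionic Claisen rearrangement on warming to 40 °C gives the dihydroxy acid F3; Me3SiCHN2 gives the dihydroxy methyl ester F4, and t-BuMe2SiCl with imidazole silylates only the primary hydroxyl to give 10.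

Step 8 (Claisen cyclisation in the presence of the enone). Risks are epimerisation at C7 through the dienolate, aldol side reactions of the C3 enolate, and slow attack on the neopentyl ester. Fallback, from 15 back to 17: close ring B before the enone exists. KOtBu in THF at 25 °C on 15, which has a single enolisable ketone, gives the bicyclic alkene diketone F5 under thermodynamic control; allylic oxidation of F5 with CrO3 and 3,5-dimethylpyrazole at −20 °C then installs the C4 carbonyl and gives 17.

**Further compounds**

F1 | step 9 | tris(trimethylsilyl) enol ether of 17 (C3=C4–OSiMe3; C8=C9(OSiMe3)–C10=C11–OSiMe3) | CC1=CC(O[Si](C)(C)C)=C[C@@H]2[C@H]1C(C)=C(O[Si](C)(C)C)C=C(O[Si](C)(C)C)[C@]2(C)CO[Si](C)(C)C(C)(C)C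
F2 | step 4 | (1S,6R)-6-hydroxy-5-methylcyclohexa-2,4-dien-1-yl 3-hydroxy-2-methylpropanoate | CC1=CC=C[C@H](OC(=O)C(C)CO)[C@@H]1O
F3 | step 4 | dihydroxy acid: desilylated analogue of 9 | CC1=C[C@H]([C@@](C)(CO)C(O)=O)C=C[C@@H]1O
F4 | step 4 | dihydroxy methyl ester: desilylated analogue of 10 | CC1=C[C@H]([C@@](C)(CO)C(=O)OC)C=C[C@@H]1O
F5 | step 8 | cis-fused bicyclic alkene diketone: 17 with CH2 at C4 | CC1=CCC[C@@H]2[C@H]1C(C)C(=O)CC(=O)[C@]2(C)CO[Si](C)(C)C(C)(C)C
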